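## Retrosynthetic overview

1. Target 25 ⇐ hydroxyquinone 23 ⇐ methoxyquinone 22 ⇐ arene 20: oxidative demethylation unveils the quinone of ring C last and makes C7–H acidic, so that C5=C6 moves to C6=C7 and C5–H is set.
2. Ring B ⇐ C5–C6 bond by vinyl addition to the C5 ketone of 17, then C7–C8 bond by Friedel–Crafts allylation.
3. Ring A and the lactone ⇐ cyclopentanone 15 in one step. The enabling feature is the δ-lactone C4–C19(=O)–O–C20–C10: its ester link on C10 tethers a diazo carbon (future C4) to the C5 ketone of a five-membered ring (C5, C10, C1, C2, C3). Insertion of C4 between C5 and C3 gives six-membered ring A, the quaternary C4 and the lactone bridge together.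
4. 15 ⇐ (R)-ketol 12 (C10 by catalytic asymmetric hydroxymethylation) ⇐ 2-arylcyclopentanone 9 ⇐ aryllithium 7 + cyclopentene oxide; arene 5 from 1,2,4-trimethoxybenzene.
5. Ring order: ring C (aromatic, bought) → five-membered precursor of ring A (bought) → ring A and lactone ring together → ring B.

Key step: step 9

Abbreviation: Ar = 2,3,5-trimethoxy-4-(propan-2-yl)phenyl; abietane locants C1 to C20 are used for positions.
Assumption: the antipode of the chiral bipyridine ligand that delivers the (R)-ketol in step 6 is taken as the one to use; its sense has to be confirmed on this substrate.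

## Route

Step 1
Reactants: 1 1,2,4-trimethoxybenzene; 2 acetone
Product: 4 2-(2,3,6-trimethoxyphenyl)propan-2-ol, via 2,3,6-trimethoxyphenyllithium 3 (not isolated)
Conditions: n-BuLi, THF, 0 °C; then acetone, −78 °C to rt; H2O
Reagents that add atoms: acetone (2), CC(C)=O
Why: Directed ortho-metalation removes the C3–H flanked by two methoxy groups, and the aryllithium adds 1,2 to acetone to give the tertiary benzylic alcohol; no stereocentre is formed.

Step 2
Reactants: 4 2-(2,3,6-trimethoxyphenyl)propan-2-ol
Product: 5 1,2,4-trimethoxy-3-(propan-2-yl)benzene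
Conditions: Et3SiH, CF3CO2H, CH2Cl2, 0 °C to rt
Reagents that add atoms: none
Why: Ionic hydrogenation, in which the cumyl cation stabilised by two ortho-methoxy groups is trapped by hydride from the silane; no stereocentre is formed.

Step 3
Reactants: 5 1,2,4-trimethoxy-3-(propan-2-yl)benzene; 6 cyclopentene oxide
Product: 8 rac-(1R,2S)-2-Ar-cyclopentan-1-ol (trans), via Ar-lithium 7 (not isolated)
Conditions: n-BuLi, THF, 0 °C to rt; then cyclopentene oxide, BF3·OEt2, −78 °C; H2O
Reagents that add atoms: cyclopentene oxide (6), C1CC2OC2C1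
Why: Directed ortho-metalation should occur at C6, which is ortho to the methoxy of the vicinal dimethoxy pair and meta to the two others (C5 is para to a methoxy group and its ortho-methoxy is twisted by the isopropyl group), and BF3-assisted SN2 opening of the meso epoxide gives the racemic trans alcohol, whose stereocentres are erased or overwritten in steps 4 to 6.

Step 4
Reactants: 8 rac-(1R,2S)-2-Ar-cyclopentan-1-ol
Product: 9 rac-2-Ar-cyclopentan-1-one
Conditions: 2-iodoxybenzoic acid (IBX), EtOAc, 75 °C
Reagents that add atoms: none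
Why: Alcohol oxidation with a hypervalent iodine reagent that tolerates the electron-rich arene; the α-aryl centre is racemic and is removed in step 5.

Step 5
Reactants: 9 rac-2-Ar-cyclopentan-1-one
Product: 10 trimethyl[(2-Ar-cyclopent-1-en-1-yl)oxy]silane
Conditions: Me3SiCl, Et3N, DMF, 80 °C
Reagents that add atoms: chlorotrimethylsilane, C[Si](C)(C)Cl
Why: Thermodynamic silyl enol ether formation places the double bond toward the aryl-bearing carbon because of conjugation and the more acidic benzylic α-hydrogen.

Step 6
Reactants: 10 trimethyl[(2-Ar-cyclopent-1-en-1-yl)oxy]silane; 11 formaldehyde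
Product: 12 (2R)-2-(hydroxymethyl)-2-Ar-cyclopentan-1-one
Conditions: aq. HCHO, Sc(OTf)3 (10 mol%), enantiopure 6,6'-bis(1-hydroxy-2,2-dimethylpropyl)-2,2'-bipyridine (12 mol%), DME/H2O, −20 °C
Reagents that add atoms: formaldehyde (11), C=O
Why: Aqueous Mukaiyama aldol hydroxymethylation of a silyl enol ether under a chiral scandium–bipyridine Lewis acid, a known catalytic asymmetric reaction type; the catalyst differentiates the enol ether faces and sets the quaternary centre C10 (R), from which all other stereocentres are relayed.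

Step 7
Reactants: 12 (2R)-2-(hydroxymethyl)-2-Ar-cyclopentan-1-one; 13 tert-butyl 2-methyl-3-oxobutanoate
Product: 14 [(1R)-2-oxo-1-Ar-cyclopentyl]methyl 2-methyl-3-oxobutanoate (epimer mixture at the acetoacetate carbon)
Conditions: toluene, 110 °C, tert-butanol distilled off
Reagents that add atoms: tert-butyl 2-methyl-3-oxobutanoate (13), CC(=O)C(C)C(=O)OC(C)(C)C
Why: Thermal acetoacetylation through an acylketene, trapped by the neopentylic alcohol under neutral conditions that avoid retro-aldol loss of formaldehyde; the new α-centre is uncontrolled and is removed in step 8.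

Step 8
Reactants: 14 [(1R)-2-oxo-1-Ar-cyclopentyl]methyl 2-methyl-3-oxobutanoate
Product: 15 [(1R)-2-oxo-1-Ar-cyclopentyl]methyl 2-diazopropanoate
Conditions: 4-acetamidobenzenesulfonyl azide, DBU, MeCN, 0 °C to rt
Reagents that add atoms: 4-acetamidobenzenesulfonyl azide, CC(=O)Nc1ccc(cc1)S(=O)(=O)N=[N+]=[N-]
Why: Regitz deacylative diazo transfer, in which the acetoacetate enolate takes up the sulfonyl azide and the acetyl group leaves on the sulfonamide nitrogen; the cyclopentanone is not activated enough to react.

Step 9
Reactants: 15 [(1R)-2-oxo-1-Ar-cyclopentyl]methyl 2-diazopropanoate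
Product: 17 (1S,5R)-1-methyl-5-Ar-3-oxabicyclo[3.3.1]nonane-2,9-dione, via diazonium betaine 16 (not isolated)
Conditions: BF3·OEt2 (1.5 equiv), CH2Cl2 (0.01 M), slow addition of 15, −78 to −20 °C
Reagents that add atoms: none
Why: Proposed new method: BF3 activates the cyclopentanone carbonyl (C5), the diazo carbon (future C4), held by the C20–O–C19 ester tether, adds to it through a six-membered transition state to give the cis-fused betaine 16, and the C5–C3 bond then migrates to C4 with loss of N2 and inversion at C4; the closest known reaction type is the intermolecular Lewis-acid (Tiffeneau–Demjanov-type) ring enlargement of cycloalkanones with α-alkyl-α-diazo esters to α-quaternary β-keto esters. The δ-lactone ring closes in the C–C addition (6-exo-trig), and ring A is closed as a cyclohexanone by the 1,2-alkyl shift, a one-carbon enlargement of the five-membered ring. The new quaternary centre C4 is controlled by C10 through the tether: a three-atom ester bridge can span C4 and C10 only in the cis (1,3-diaxial) sense, which puts C19 β and methyl α. The step needs migration of the methylene C3 rather than the quaternary aryl-bearing C10 or epoxide closure. This should be secured by the known preference for migration of the less substituted carbon in such homologations and by the betaine geometry, in which the methyl on C4 avoids the aryl-bearing C10 and so places N2 antiperiplanar to C5–C3. High dilution and slow addition should suppress intermolecular reaction.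

Step 10
Reactants: 17 (1S,5R)-1-methyl-5-Ar-3-oxabicyclo[3.3.1]nonane-2,9-dione; 18 vinylmagnesium bromide
Product: 19 (1S,5R)-9-ethenyl-9-hydroxy-1-methyl-5-Ar-3-oxabicyclo[3.3.1]nonan-2-one (C9 configuration not assigned)
Conditions: CH2=CHMgBr, LaCl3·2LiCl (30 mol%), THF, −40 to 0 °C; H2O
Reagents that add atoms: vinylmagnesium bromide (18), C=C[Mg]Br
Why: 1,2-Addition of a vinyl Grignard reagent (lanthanum-assisted) to the non-enolisable bridge ketone, which is more electrophilic than the neopentylic lactone carbonyl; the new carbinol centre is not controlled and is destroyed in step 11.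

Step 11
Reactants: 19 (1S,5R)-9-ethenyl-9-hydroxy-1-methyl-5-Ar-3-oxabicyclo[3.3.1]nonan-2-one
Product: 20 (4S,10R)-11,12,14-trimethoxyabieta-5,8,11,13-tetraen-19,20-olide
Conditions: BF3·OEt2, CH2Cl2, −40 to 0 °C
Reagents that add atoms: none
Why: Intramolecular Friedel–Crafts allylation (SN1'), in which the allyl cation from the tertiary allylic alcohol is attacked at its unsubstituted terminus C7 by C8, the only free arene position and activated by ortho and para methoxy groups, in a six-membered closure; no stereocentre is formed.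

Step 12
Reactants: 20 (4S,10R)-11,12,14-trimethoxyabieta-5,8,11,13-tetraen-19,20-olide
Product: 22 (4S,5R,10R)-12-methoxy-11,14-dioxoabieta-6,8,12-trien-19,20-olide, via 5-ene methoxyquinone 21 (not isolated)
Conditions: (NH4)2Ce(NO3)6, MeCN/H2O, 0 °C; then DBU (10 mol%), CH2Cl2, 0 °C, Ar
Reagents that add atoms: water, O
Why: Oxidative demethylation of the para-dimethoxy pair by tetravalent cerium should give the 11,14-quinone with the 12-methoxy group kept as a vinylogous ester, after which base-mediated prototropic isomerisation through the extended dienolate (C7–H is now γ to the C11 carbonyl and allylic) moves the double bond into conjugation; C5 is protonated reversibly, so the trans ring fusion (5α-H, C6 equatorial on ring A) is expected as the thermodynamic product.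

Step 13
Reactants: 22 (4S,5R,10R)-12-methoxy-11,14-dioxoabieta-6,8,12-trien-19,20-olide
Product: 23 (4S,5R,10R)-12-hydroxy-11,14-dioxoabieta-6,8,12-trien-19,20-olide
Conditions: LiOH, THF/H2O, 0 °C, Ar; then 1 M HCl
Reagents that add atoms: lithium hydroxide, [Li+].[OH-]
Why: Addition–elimination hydrolysis of the vinylogous methyl ester (methoxyquinone to hydroxyquinone); the hindered bridged lactone should survive or re-close on acidification, and no stereocentre is touched.

Step 14
Reactants: 23 (4S,5R,10R)-12-hydroxy-11,14-dioxoabieta-6,8,12-trien-19,20-olide; 24 acetic anhydride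
Product: 25 (4S,5R,10R)-12-acetoxy-11,14-dioxoabieta-6,8,12-trien-19,20-olide (target, CNP0596241.1)
Conditions: Ac2O, pyridine, DMAP (cat.), CH2Cl2, 0 °C to rt
Reagents that add atoms: acetic anhydride (24), CC(=O)OC(C)=O
Why: O-Acylation of the acidic hydroxyquinone under nucleophilic catalysis; no stereocentre is affected.

## Compound list

1 | 1,2,4-trimethoxybenzene | COc1ccc(OC)c(OC)c1 | starting material
2 | acetone | CC(C)=O | starting material
3 | 2,3,6-trimethoxyphenyllithium | [Li]c1c(OC)ccc(OC)c1OC | intermediate
4 | 2-(2,3,6-trimethoxyphenyl)propan-2-ol | CC(C)(O)c1c(OC)ccc(OC)c1OC | intermediate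
5 | 1,2,4-trimethoxy-3-(propan-2-yl)benzene | CC(C)c1c(OC)ccc(OC)c1OC | intermediate
6 | cyclopentene oxide | C1CC2OC2C1 | starting material
7 | [2,3,5-trimethoxy-4-(propan-2-yl)phenyl]lithium | CC(C)c1c(OC)cc([Li])c(OC)c1OC | intermediate
8 | rac-(1R,2S)-2-Ar-cyclopentan-1-ol (trans; one enantiomer drawn) | O[C@@H]1CCC[C@H]1c1cc(OC)c(C(C)C)c(OC)c1OC | intermediate
9 | rac-2-Ar-cyclopentan-1-one | O=C1CCCC1c1cc(OC)c(C(C)C)c(OC)c1OC | intermediate
10 | trimethyl[(2-Ar-cyclopent-1-en-1-yl)oxy]silane | C[Si](C)(C)OC1=C(c2cc(OC)c(C(C)C)c(OC)c2OC)CCC1 | intermediate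
11 | formaldehyde | C=O | starting material
12 | (2R)-2-(hydroxymethyl)-2-Ar-cyclopentan-1-one | OC[C@]1(c2cc(OC)c(C(C)C)c(OC)c2OC)CCCC1=O | intermediate
13 | tert-butyl 2-methyl-3-oxobutanoate | CC(=O)C(C)C(=O)OC(C)(C)C | starting material
14 | [(1R)-2-oxo-1-Ar-cyclopentyl]methyl 2-methyl-3-oxobutanoate (epimers at the acetoacetate carbon) | CC(=O)C(C)C(=O)OC[C@]1(c2cc(OC)c(C(C)C)c(OC)c2OC)CCCC1=O | intermediate
15 | [(1R)-2-oxo-1-Ar-cyclopentyl]methyl 2-diazopropanoate | CC(=[N+]=[N-])C(=O)OC[C@]1(c2cc(OC)c(C(C)C)c(OC)c2OC)CCCC1=O | intermediate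
16 | cis-fused diazonium betaine (drawn as free zwitterion; alkoxide bound to BF3 in the flask) | [O-][C@]12CCC[C@@]1(c3cc(OC)c(C(C)C)c(OC)c3OC)COC(=O)[C@]2(C)[N+]#N | intermediate
17 | (1S,5R)-1-methyl-5-Ar-3-oxabicyclo[3.3.1]nonane-2,9-dione | C[C@@]12CCC[C@@](c3cc(OC)c(C(C)C)c(OC)c3OC)(COC1=O)C2=O | intermediate
18 | vinylmagnesium bromide | C=C[Mg]Br | starting material
19 | (1S,5R)-9-ethenyl-9-hydroxy-1-methyl-5-Ar-3-oxabicyclo[3.3.1]nonan-2-one (C9 not assigned) | C[C@@]12CCC[C@@](c3cc(OC)c(C(C)C)c(OC)c3OC)(COC1=O)C2(O)C=C | intermediate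
20 | (4S,10R)-11,12,14-trimethoxyabieta-5,8,11,13-tetraen-19,20-olide | C[C@@]12CCC[C@]3(COC1=O)c4c(OC)c(OC)c(C(C)C)c(OC)c4CC=C23 | intermediate
21 | (4S,10R)-12-methoxy-11,14-dioxoabieta-5,8,12-trien-19,20-olide | COC1=C(C(C)C)C(=O)C2=C(C1=O)[C@]13CCC[C@](C)(C(=O)OC1)C3=CC2 | intermediate
22 | (4S,5R,10R)-12-methoxy-11,14-dioxoabieta-6,8,12-trien-19,20-olide | COC1=C(C(C)C)C(=O)C2=C(C1=O)[C@]13CCC[C@](C)(C(=O)OC1)[C@@H]3C=C2 | intermediate
23 | (4S,5R,10R)-12-hydroxy-11,14-dioxoabieta-6,8,12-trien-19,20-olide | OC1=C(C(C)C)C(=O)C2=C(C1=O)[C@]13CCC[C@](C)(C(=O)OC1)[C@@H]3C=C2 | intermediate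
24 | acetic anhydride | CC(=O)OC(C)=O | starting material
25 | (4S,5R,10R)-12-acetoxy-11,14-dioxoabieta-6,8,12-trien-19,20-olide | CC(=O)OC1=C(C(C)C)C(=O)C2=C(C1=O)[C@]13CCC[C@](C)(C(=O)OC1)[C@@H]3C=C2 | target

## Step count and main risks

Total step count: 14. Longest linear sequence: 14 steps, from 1,2,4-trimethoxybenzene.

**Step 9 (Proposed new method).** The wrong bond may migrate (the aryl-bearing C10 instead of C3), the betaine may close to an epoxide, or the ester tether may fail to reach the s-cis rotamer needed for the six-membered closure, so that the diazo group decomposes before it reaches the hindered ketone. The fallback uses the known intermolecular homologation and sets out from 12. Silylation (TBSCl, imidazole) should give (2R)-2-{[tert-butyl(dimethyl)silyl]oxymethyl}-2-Ar-cyclopentan-1-one F1. BF3·OEt2-promoted ring enlargement with methyl 2-diazopropanoate, an established reaction type in which the methylene carbon migrates, should give methyl (3R)-3-{[tert-butyl(dimethyl)silyl]oxymethyl}-1-methyl-2-oxo-3-Ar-cyclohexane-1-carboxylate F2 as a mixture of C1 epimers; ring A still arises from the five-membered ring. HF·pyridine followed by TsOH in toluene removes the silyl group and closes the lactone of the cis epimer, which rejoins the route at 17. The trans hydroxy ester, methyl (1R,3R)-3-(hydroxymethyl)-1-methyl-2-oxo-3-Ar-cyclohexane-1-carboxylate F3, cannot lactonise and is separated.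

**Step 10.** Addition may fail at the doubly neopentylic bridge ketone, the reagent may attack the lactone carbonyl instead, or the alkoxide may open the β-keto lactone by retro-Claisen cleavage. The fallback avoids organometallic addition and sets out from 17. Friedel–Crafts acetylation at C8 (AcCl, SnCl4) should give (1S,5R)-5-[2-acetyl-3,5,6-trimethoxy-4-(propan-2-yl)phenyl]-1-methyl-3-oxabicyclo[3.3.1]nonane-2,9-dione F4. TsOH-mediated intramolecular aldol condensation of the methyl ketone onto the C5 ketone closes ring B as (4S,10R)-11,12,14-trimethoxy-7-oxoabieta-5,8,11,13-tetraen-19,20-olide F5. Luche reduction (NaBH4, CeCl3·7H2O) gives the allylic alcohol (4S,10R)-7-hydroxy-11,12,14-trimethoxyabieta-5,8,11,13-tetraen-19,20-olide F6, and ionic deoxygenation (Et3SiH, CF3CO2H), with hydride delivered to the benzylic terminus, comes back to the route at 20.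

**Step 6.** Facial selection at the tetrasubstituted enol ether may be poor (low enantiomeric purity at the quaternary centre), or desilylation back to 9 may outrun the aldol addition. The fallback replaces asymmetric catalysis by resolution and sets out from 10. Sc(OTf)3 without ligand and aqueous formaldehyde should give racemic 2-(hydroxymethyl)-2-Ar-cyclopentan-1-one F7. Lipase-catalysed transesterification with vinyl acetate acetylates one enantiomer, drawn here as [(1S)-2-oxo-1-Ar-cyclopentyl]methyl acetate F8, and leaves the (R)-alcohol, which rejoins the route at 12. If the enzyme prefers the (R)-alcohol, its acetate is cleaved with the same lipase in buffer.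

## Further compounds

F1 | step 9 | (2R)-2-{[tert-butyl(dimethyl)silyl]oxymethyl}-2-Ar-cyclopentan-1-one | CC(C)(C)[Si](C)(C)OC[C@]1(c2cc(OC)c(C(C)C)c(OC)c2OC)CCCC1=O
F2 | step 9 | methyl (3R)-3-{[tert-butyl(dimethyl)silyl]oxymethyl}-1-methyl-2-oxo-3-Ar-cyclohexane-1-carboxylate (C1 epimer mixture) | COC(=O)C1(C)CCC[C@@](c2cc(OC)c(C(C)C)c(OC)c2OC)(CO[Si](C)(C)C(C)(C)C)C1=O
F3 | step 9 | methyl (1R,3R)-3-(hydroxymethyl)-1-methyl-2-oxo-3-Ar-cyclohexane-1-carboxylate (trans, not lactonising) | COC(=O)[C@]1(C)CCC[C@@](c2cc(OC)c(C(C)C)c(OC)c2OC)(CO)C1=O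
F4 | step 10 | (1S,5R)-5-[2-acetyl-3,5,6-trimethoxy-4-(propan-2-yl)phenyl]-1-methyl-3-oxabicyclo[3.3.1]nonane-2,9-dione | C[C@@]12CCC[C@@](c3c(C(C)=O)c(OC)c(C(C)C)c(OC)c3OC)(COC1=O)C2=O
F5 | step 10 | (4S,10R)-11,12,14-trimethoxy-7-oxoabieta-5,8,11,13-tetraen-19,20-olide | C[C@@]12CCC[C@]3(COC1=O)c4c(OC)c(OC)c(C(C)C)c(OC)c4C(=O)C=C23
F6 | step 10 | (4S,10R)-7-hydroxy-11,12,14-trimethoxyabieta-5,8,11,13-tetraen-19,20-olide (C7 epimers) | C[C@@]12CCC[C@]3(COC1=O)c4c(OC)c(OC)c(C(C)C)c(OC)c4C(O)C=C23
F7 | step 6 | rac-2-(hydroxymethyl)-2-Ar-cyclopentan-1-one | OCC1(c2cc(OC)c(C(C)C)c(OC)c2OC)CCCC1=O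
F8 | step 6 | [(1S)-2-oxo-1-Ar-cyclopentyl]methyl acetate | CC(=O)OC[C@@]1(c2cc(OC)c(C(C)C)c(OC)c2OC)CCCC1=O
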